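**Plan**

- Retrosynthesis: after removal of three O-substituents (two aryl silyl ethers and the 2'-O-methyl of ring B), both ring C bonds C3–C4 and O1–C2 are cut in one retro oxa-Diels–Alder step. Each half is traced back through C=O and C=C reduction levels to one chalcone, which is cut at its enone C=C into an acetophenone and a benzaldehyde.
- Enabling feature: O1–C8a–C4a–C4 is a latent o-quinone methide (the ring A phenol oxygen is ortho to the benzylic, styryl-bearing C4, and the 7-OMe is para to C4). C2–C3 is a latent E-styrene polarised by the 2,4-dioxygenated ring B. Both halves are C6–C3–C6 units with the same oxygenation.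
- Forward: Claisen–Schmidt chalcone, then monosilylation. Branch a: 1,2-reduction to the allylic alcohol (diene precursor). Branch b: C=C hydrogenation, C=O reduction and dehydration to the E-2-alkenylphenol (dienophile). One cycloaddition joins the two C15 halves and forms ring C; O-methylation and desilylation finish.
- Stereochemistry: all three stereocentres arise in the cycloaddition. The E alkene gives C2/C3 trans; the E-o-quinone methide with endo approach gives C2/C4 cis and so C3/C4 trans. A chiral phosphoric acid, hydrogen-bonded to the o-quinone methide carbonyl and to the free 2-OH of the dienophile (the later 2'-OMe), sets the absolute configuration (2R,3R,4R).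

Key step: step 7

Assumption: the (R)-configured phosphoric acid is taken to deliver the (2R,3R,4R) series; should the sense of induction be the opposite, the (S)-catalyst is used and nothing else changes.

**Route**

Step 1
Reactants: 1 paeonol, 1-(2-hydroxy-4-methoxyphenyl)ethanone; 2 4-hydroxybenzaldehyde
Product: 3 (E)-1-(2-hydroxy-4-methoxyphenyl)-3-(4-hydroxyphenyl)prop-2-en-1-one
Conditions: KOH (60% aq., excess), EtOH, 0 °C → rt, 48–72 h; then 2 M HCl to pH 3
Reagents that add atoms: none
Why: Claisen–Schmidt condensation (crossed aldol, then E1cB loss of water) of a methyl ketone with a non-enolisable aldehyde; excess base carries both phenoxides and the conjugated E enone should form under thermodynamic control.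

Step 2
Reactants: 3 (E)-1-(2-hydroxy-4-methoxyphenyl)-3-(4-hydroxyphenyl)prop-2-en-1-one
Product: 4 (E)-1-(2-hydroxy-4-methoxyphenyl)-3-{4-[(triisopropylsilyl)oxy]phenyl}prop-2-en-1-one
Conditions: TIPSCl (1.1 equiv), imidazole (2.2 equiv), DMF, 0 °C → rt
Reagents that add atoms: triisopropylsilyl chloride (TIPSCl), CC(C)[Si](Cl)(C(C)C)C(C)C
Why: Silylation should be selective for the free 4-OH because the 2'-OH is hydrogen-bonded to the ketone and hindered; the silyl ether later blocks the p-quinone methide tautomer of the cation and keeps this oxygen out of the methylation.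

Step 3
Reactants: 4 (E)-1-(2-hydroxy-4-methoxyphenyl)-3-{4-[(triisopropylsilyl)oxy]phenyl}prop-2-en-1-one
Product: 5 rac-(E)-2-(1-hydroxy-3-{4-[(triisopropylsilyl)oxy]phenyl}prop-2-en-1-yl)-5-methoxyphenol
Conditions: NaBH4, CeCl3·7H2O, MeOH/THF, −40 → −20 °C; pH 7 phosphate buffer; used crude and at once in step 7
Reagents that add atoms: none
Why: Luche reduction should give 1,2-addition of hydride to the enone; the carbinol centre may be racemic because it is erased when the alcohol is ionised in step 7.

Step 4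
Reactants: 4 (E)-1-(2-hydroxy-4-methoxyphenyl)-3-{4-[(triisopropylsilyl)oxy]phenyl}prop-2-en-1-one
Product: 6 1-(2-hydroxy-4-methoxyphenyl)-3-{4-[(triisopropylsilyl)oxy]phenyl}propan-1-one
Conditions: H2 (1 atm), 10% Pd/C, EtOAc, rt, stopped after uptake of one equivalent
Reagents that add atoms: none
Why: Heterogeneous catalytic hydrogenation of the enone C=C; the hydrogen-bonded, electron-rich aryl ketone and the aryl silyl ether should not react at 1 atm.

Step 5
Reactants: 6 1-(2-hydroxy-4-methoxyphenyl)-3-{4-[(triisopropylsilyl)oxy]phenyl}propan-1-one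
Product: 7 rac-2-(1-hydroxy-3-{4-[(triisopropylsilyl)oxy]phenyl}propyl)-5-methoxyphenol
Conditions: NaBH4, MeOH/THF, 0 °C → rt; sat. aq. NH4Cl
Reagents that add atoms: none
Why: Borohydride reduction of the aryl ketone to the benzylic alcohol; its stereocentre is removed in the next step.

Step 6
Reactants: 7 rac-2-(1-hydroxy-3-{4-[(triisopropylsilyl)oxy]phenyl}propyl)-5-methoxyphenol
Product: 8 (E)-5-methoxy-2-(3-{4-[(triisopropylsilyl)oxy]phenyl}prop-1-en-1-yl)phenol
Conditions: TsOH·H2O (5 mol %), 4 Å MS, toluene (0.02 M), 80 °C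
Reagents that add atoms: none
Why: Acid-catalysed E1-type dehydration at the benzylic carbon activated by ortho-OH and para-OMe; proton loss from the neighbouring CH2 should give the ring-conjugated E alkene under thermodynamic control, and high dilution disfavours bimolecular side reactions.

Step 7
Reactants: 5 rac-(E)-2-(1-hydroxy-3-{4-[(triisopropylsilyl)oxy]phenyl}prop-2-en-1-yl)-5-methoxyphenol; 8 (E)-5-methoxy-2-(3-{4-[(triisopropylsilyl)oxy]phenyl}prop-1-en-1-yl)phenol
Product: 10 2-[(2R,3R,4R)-7-methoxy-3-{4-[(triisopropylsilyl)oxy]benzyl}-4-[(E)-2-{4-[(triisopropylsilyl)oxy]phenyl}ethenyl]-3,4-dihydro-2H-chromen-2-yl]-5-methoxyphenol, via o-quinone methide 9 (not isolated)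
Conditions: (R)-3,3'-bis(2,4,6-triisopropylphenyl)-1,1'-binaphthyl-2,2'-diyl hydrogen phosphate, (R)-TRIP (10 mol %), 4 Å MS, toluene, 0 °C → rt; 5 added slowly to 8 (1.2 equiv) and the catalyst
Reagents that add atoms: none
Why: The phosphoric acid ionises the doubly activated (benzylic and allylic, ortho-OH, para-OMe) carbinol of 5 with loss of water and holds the resulting E-configured o-quinone methide 9 by a hydrogen bond to its carbonyl oxygen while its phosphoryl oxygen binds the free 2-OH of 8; the electron-rich alkene then adds in an asynchronous inverse-electron-demand oxa-Diels–Alder reaction in which the C3–C4 bond (benzyl-bearing alkene carbon to methide carbon) runs ahead of the O1–C2 bond. The closest known reaction type is the chiral-phosphoric-acid-catalysed [4+2] cycloaddition of o-quinone methides generated from o-hydroxybenzyl alcohols with o-hydroxystyrenes. Ring C (the pyran ring) closes in a [4π+2π] mode from the O=C8a–C4a=C4 heterodiene and the C2=C3 alkene, driven by rearomatisation of ring A. C2/C3 trans follows suprafacially from the E alkene of 8, C2/C4 cis (hence C3/C4 trans) from the E geometry of 9 combined with endo orientation of the 2-hydroxy-4-methoxyphenyl group, which the two-point hydrogen bonding enforces and which also gives the all-equatorial chroman, and the absolute configuration comes from the 3,3'-aryl pocket of the catalyst shielding one face of bound 9. The step needs bond formation at C4 (1,4) and not at the styryl terminus (1,6), and at the alkene and not at the electron-rich arene carbons: only attack at C4 lets the oxygen close a six-membered ring in the same event, the hydrogen-bonded assembly places the alkene carbon over C4, and the silyl ether prevents the competing p-quinone methide. The carbinol stereocentre of 5 is lost on ionisation, so racemic 5 should converge on one product.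

Step 8
Reactants: 10 2-[(2R,3R,4R)-7-methoxy-3-{4-[(triisopropylsilyl)oxy]benzyl}-4-[(E)-2-{4-[(triisopropylsilyl)oxy]phenyl}ethenyl]-3,4-dihydro-2H-chromen-2-yl]-5-methoxyphenol
Product: 11 (2R,3R,4R)-2-(2,4-dimethoxyphenyl)-7-methoxy-3-{4-[(triisopropylsilyl)oxy]benzyl}-4-[(E)-2-{4-[(triisopropylsilyl)oxy]phenyl}ethenyl]-3,4-dihydro-2H-chromene
Conditions: MeI (3 equiv), K2CO3 (2 equiv), acetone, rt
Reagents that add atoms: iodomethane (MeI), CI
Why: Williamson O-methylation of the only free phenol, the hydrogen-bonding handle of step 7; the anhydrous mild base should leave the aryl silyl ethers and the three stereocentres untouched.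

Step 9
Reactants: 11 (2R,3R,4R)-2-(2,4-dimethoxyphenyl)-7-methoxy-3-{4-[(triisopropylsilyl)oxy]benzyl}-4-[(E)-2-{4-[(triisopropylsilyl)oxy]phenyl}ethenyl]-3,4-dihydro-2H-chromene
Product: 12 caraganin C, 4-{[(2R,3R,4R)-2-(2,4-dimethoxyphenyl)-4-[(E)-2-(4-hydroxyphenyl)ethenyl]-7-methoxy-3,4-dihydro-2H-chromen-3-yl]methyl}phenol
Conditions: Bu4NF (2.4 equiv), AcOH (2.4 equiv), THF, 0 °C
Reagents that add atoms: none
Why: Fluoride-induced cleavage of both aryl Si–O bonds; the acetic acid buffer protonates the phenoxides as they form, so the benzylic ether at C2 and the styrene should not be exposed to base.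

**Compound list**

1 | paeonol, 1-(2-hydroxy-4-methoxyphenyl)ethanone | CC(=O)c1ccc(OC)cc1O | starting material
2 | 4-hydroxybenzaldehyde | O=Cc1ccc(O)cc1 | starting material
3 | (E)-1-(2-hydroxy-4-methoxyphenyl)-3-(4-hydroxyphenyl)prop-2-en-1-one | COc1ccc(C(=O)/C=C/c2ccc(O)cc2)c(O)c1 | intermediate
4 | (E)-1-(2-hydroxy-4-methoxyphenyl)-3-{4-[(triisopropylsilyl)oxy]phenyl}prop-2-en-1-one | COc1ccc(C(=O)/C=C/c2ccc(O[Si](C(C)C)(C(C)C)C(C)C)cc2)c(O)c1 | intermediate
5 | rac-(E)-2-(1-hydroxy-3-{4-[(triisopropylsilyl)oxy]phenyl}prop-2-en-1-yl)-5-methoxyphenol | COc1ccc(C(O)/C=C/c2ccc(O[Si](C(C)C)(C(C)C)C(C)C)cc2)c(O)c1 | intermediate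
6 | 1-(2-hydroxy-4-methoxyphenyl)-3-{4-[(triisopropylsilyl)oxy]phenyl}propan-1-one | COc1ccc(C(=O)CCc2ccc(O[Si](C(C)C)(C(C)C)C(C)C)cc2)c(O)c1 | intermediate
7 | rac-2-(1-hydroxy-3-{4-[(triisopropylsilyl)oxy]phenyl}propyl)-5-methoxyphenol | COc1ccc(C(O)CCc2ccc(O[Si](C(C)C)(C(C)C)C(C)C)cc2)c(O)c1 | intermediate
8 | (E)-5-methoxy-2-(3-{4-[(triisopropylsilyl)oxy]phenyl}prop-1-en-1-yl)phenol | COc1ccc(/C=C/Cc2ccc(O[Si](C(C)C)(C(C)C)C(C)C)cc2)c(O)c1 | intermediate
9 | o-quinone methide, (6E)-3-methoxy-6-[(2E)-3-{4-[(triisopropylsilyl)oxy]phenyl}prop-2-en-1-ylidene]cyclohexa-2,4-dien-1-one (not isolated) | COC1=CC(=O)/C(=C/C=C/c2ccc(O[Si](C(C)C)(C(C)C)C(C)C)cc2)C=C1 | intermediate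
10 | 2-[(2R,3R,4R)-7-methoxy-3-{4-[(triisopropylsilyl)oxy]benzyl}-4-[(E)-2-{4-[(triisopropylsilyl)oxy]phenyl}ethenyl]-3,4-dihydro-2H-chromen-2-yl]-5-methoxyphenol | COc1ccc2c(c1)O[C@@H](c1ccc(OC)cc1O)[C@H](Cc1ccc(O[Si](C(C)C)(C(C)C)C(C)C)cc1)[C@H]2/C=C/c1ccc(O[Si](C(C)C)(C(C)C)C(C)C)cc1 | intermediate
11 | (2R,3R,4R)-2-(2,4-dimethoxyphenyl)-7-methoxy-3-{4-[(triisopropylsilyl)oxy]benzyl}-4-[(E)-2-{4-[(triisopropylsilyl)oxy]phenyl}ethenyl]-3,4-dihydro-2H-chromene | COc1ccc2c(c1)O[C@@H](c1ccc(OC)cc1OC)[C@H](Cc1ccc(O[Si](C(C)C)(C(C)C)C(C)C)cc1)[C@H]2/C=C/c1ccc(O[Si](C(C)C)(C(C)C)C(C)C)cc1 | intermediate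
12 | caraganin C, 4-{[(2R,3R,4R)-2-(2,4-dimethoxyphenyl)-4-[(E)-2-(4-hydroxyphenyl)ethenyl]-7-methoxy-3,4-dihydro-2H-chromen-3-yl]methyl}phenol | COc1ccc2c(c1)O[C@@H](c1ccc(OC)cc1OC)[C@H](Cc1ccc(O)cc1)[C@H]2/C=C/c1ccc(O)cc1 | target

**Step count and risks**

Total step count: 9. Longest linear sequence: 8 steps (steps 1, 2, 4, 5, 6, 7, 8, 9); step 3 is the one-step side branch.

The three steps most likely to fail:

Step 7. What may go wrong: insufficient enantiofacial discrimination by the catalyst, or leakage of the o-quinone methide into 1,6-addition at the styryl terminus, Friedel–Crafts alkylation of the resorcinol-type rings, or oxa-6π closure. Fallback (resolution in place of catalyst control), setting out from 5 and 8: the cycloaddition is run with achiral diphenyl phosphate, (PhO)2P(O)OH, in toluene. The E geometries and the endo preference still fix the relative configuration, so this should give the racemic all-trans cycloadduct F1. Acylation of its free phenol with (1S)-camphanic chloride (Et3N, DMAP, CH2Cl2) gives two diastereomers, the (2R,3R,4R)-configured camphanate F2 and the (2S,3S,4S)-configured camphanate F3, to be separated by chromatography or crystallisation. Ammonolysis of F2 (NH3, MeOH, 0 °C), which spares the aryl silyl ethers, comes back to the route at 10.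

Step 3. What may go wrong: ionisation of the very labile allylic alcohol in the Lewis acidic methanolic medium or on work-up, leading to cyclodehydration or solvolysis before use, and competing 1,4-reduction. Fallback (the cyclised form is made on purpose and used as the stable o-quinone methide reservoir), setting out from 4: reduction with NaBH4 in THF/EtOH followed by AcOH should give the racemic 7-methoxy-2-{4-[(triisopropylsilyl)oxy]phenyl}-2H-chromene F4, which can be purified and stored. Under the acid of step 7 (a more acidic chiral N-triflyl phosphoramide if needed), C2–O1 ionisation of F4 regenerates 9 in the presence of 8, and the sequence comes back to the route at 10.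

Step 6. What may go wrong: trapping of the transient o-quinone methide by alkene already formed (dimerisation by [4+2] addition), cationic oligomerisation, or incomplete E selectivity. Fallback (the phenol is capped so that the elimination cannot pass through an o-quinone methide), setting out from 6: O-allylation (allyl bromide, K2CO3, acetone, reflux) gives the allyl ether ketone F5. NaBH4 reduction gives the allyl ether alcohol F6. Dehydration with catalytic TsOH·H2O in toluene gives the allyl ether E-alkene F7. Deallylation with Pd(PPh3)4 (catalytic) and morpholine in THF at rt comes back to the route at 8.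

Further compounds
F1 | step 7 | racemic cycloadduct, (2R,3R,4R)- and (2S,3S,4S)-enantiomers of 10 in equal amounts | COc1ccc2c(c1)O[C@@H](c1ccc(OC)cc1O)[C@H](Cc1ccc(O[Si](C(C)C)(C(C)C)C(C)C)cc1)[C@H]2/C=C/c1ccc(O[Si](C(C)C)(C(C)C)C(C)C)cc1.COc1ccc2c(c1)O[C@H](c1ccc(OC)cc1O)[C@@H](Cc1ccc(O[Si](C(C)C)(C(C)C)C(C)C)cc1)[C@@H]2/C=C/c1ccc(O[Si](C(C)C)(C(C)C)C(C)C)cc1
F2 | step 7 | (2R,3R,4R)-configured camphanate, 2-[(2R,3R,4R)-7-methoxy-3-{4-[(triisopropylsilyl)oxy]benzyl}-4-[(E)-2-{4-[(triisopropylsilyl)oxy]phenyl}ethenyl]-3,4-dihydro-2H-chromen-2-yl]-5-methoxyphenyl (1S,4R)-4,7,7-trimethyl-3-oxo-2-oxabicyclo[2.2.1]heptane-1-carboxylate | COc1ccc2c(c1)O[C@@H](c1ccc(OC)cc1OC(=O)[C@]34OC(=O)[C@](C)(CC3)C4(C)C)[C@H](Cc1ccc(O[Si](C(C)C)(C(C)C)C(C)C)cc1)[C@H]2/C=C/c1ccc(O[Si](C(C)C)(C(C)C)C(C)C)cc1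
F3 | step 7 | (2S,3S,4S)-configured camphanate, diastereomer of F2 with the same (1S,4R)-acyl group | COc1ccc2c(c1)O[C@H](c1ccc(OC)cc1OC(=O)[C@]34OC(=O)[C@](C)(CC3)C4(C)C)[C@@H](Cc1ccc(O[Si](C(C)C)(C(C)C)C(C)C)cc1)[C@@H]2/C=C/c1ccc(O[Si](C(C)C)(C(C)C)C(C)C)cc1
F4 | step 3 | rac-7-methoxy-2-{4-[(triisopropylsilyl)oxy]phenyl}-2H-chromene | COc1ccc2C=CC(c3ccc(O[Si](C(C)C)(C(C)C)C(C)C)cc3)Oc2c1
F5 | step 6 | 1-[4-methoxy-2-(prop-2-en-1-yloxy)phenyl]-3-{4-[(triisopropylsilyl)oxy]phenyl}propan-1-one | COc1ccc(C(=O)CCc2ccc(O[Si](C(C)C)(C(C)C)C(C)C)cc2)c(OCC=C)c1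
F6 | step 6 | rac-1-[4-methoxy-2-(prop-2-en-1-yloxy)phenyl]-3-{4-[(triisopropylsilyl)oxy]phenyl}propan-1-ol | COc1ccc(C(O)CCc2ccc(O[Si](C(C)C)(C(C)C)C(C)C)cc2)c(OCC=C)c1
F7 | step 6 | (E)-triisopropyl(4-{3-[4-methoxy-2-(prop-2-en-1-yloxy)phenyl]prop-2-en-1-yl}phenoxy)silane | COc1ccc(/C=C/Cc2ccc(O[Si](C(C)C)(C(C)C)C(C)C)cc2)c(OCC=C)c1
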